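**Plan**

- Numbering: naphthalene C1 carries the 3,4,5-trimethoxyphenyl ring C, C2 and C3 the methyls, C6 the hydroxyl and C7 the methoxyl; ring A is the oxygenated ring (C4a, C5–C8, C8a), ring B the carbon-substituted ring (C1–C4, C4a, C8a).
- Enabling feature: C1, the carbon that bears ring C, lies between C2 (an alkene carbon before ring closure) and C8a (a ring A carbon para to the C6 oxygen). C1 and ring C can therefore be supplied as the carbonyl carbon of 3,4,5-trimethoxybenzaldehyde, which acts as an electrophile twice.
- Retrosynthesis: the O–benzyl bond and the C1/C2 dehydrogenation are undone first, then C1–C2 and C1–C8a are cut together, and last C3–C4 between a benzylic bromide and a but-2-en-2-yl Grignard reagent.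
- Forward: ring A comes from isovanillin, the side chain is joined at C3–C4 by copper-catalysed coupling, ring B closes when the aldehyde carbon is inserted, then ring B is aromatised and the phenol is freed.
- Stereochemistry: the target has no stereocentre. C1 and C2 are sp3 only in the dihydronaphthalene and are flattened by DDQ; the side-chain alkene geometry is lost in the C3 cation.

Key step: step 5

Remark: commercial 2-bromobut-2-ene is an E/Z mixture and its Grignard reagent does not hold its geometry, so 5, 6, 7 and 9 are written without alkene descriptors, and 9 and 10 are racemic diastereomer mixtures. All isomers converge at 11.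

**Step 1**
Reactants: 1 isovanillin (3-hydroxy-4-methoxybenzaldehyde)
Product: 2 3-(benzyloxy)-4-methoxybenzaldehyde
Conditions: BnBr, K2CO3, DMF, 60 °C
Reagents that add atoms: benzyl bromide, BrCc1ccccc1
Why: Williamson ether synthesis, the phenoxide displacing bromide; the benzyl ether keeps the oxygen para to the later ring-closure site electron-donating and can be removed at the end without touching the four methyl ethers.

**Step 2**
Reactants: 2 3-(benzyloxy)-4-methoxybenzaldehyde
Product: 3 [3-(benzyloxy)-4-methoxyphenyl]methanol
Conditions: NaBH4, MeOH, 0 °C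
Reagents that add atoms: none
Why: Borohydride reduction of an aryl aldehyde is chemoselective and leaves both ethers untouched.

**Step 3**
Reactants: 3 [3-(benzyloxy)-4-methoxyphenyl]methanol
Product: 4 2-(benzyloxy)-4-(bromomethyl)-1-methoxybenzene
Conditions: PBr3, CH2Cl2, 0 °C; used crude
Reagents that add atoms: phosphorus tribromide, BrP(Br)Br
Why: Bromination of a benzylic alcohol with PBr3 (phosphite ester, then SN2 displacement by bromide) is standard for alkoxybenzyl alcohols, and the labile para-methoxybenzylic bromide is taken on without purification.

**Step 4**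
Reactants: 4 2-(benzyloxy)-4-(bromomethyl)-1-methoxybenzene; 5 2-bromobut-2-ene (E/Z mixture)
Product: 7 2-(benzyloxy)-1-methoxy-4-(2-methylbut-2-en-1-yl)benzene (E/Z mixture), via but-2-en-2-ylmagnesium bromide 6 (not isolated)
Conditions: 5, Mg turnings, THF, reflux; then 4, CuI (5 mol %), THF, −30 °C to rt
Reagents that add atoms: magnesium, [Mg] (held only in intermediate 6, leaves as MgBr2)
Why: Copper-catalysed cross-coupling of an alkenyl Grignard reagent with a benzylic bromide forms the sp3–sp2 bond C3–C4 faster than uncatalysed Wurtz coupling, and the alkene geometry need not be controlled.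

**Step 5**
Reactants: 7 2-(benzyloxy)-1-methoxy-4-(2-methylbut-2-en-1-yl)benzene (E/Z mixture); 8 3,4,5-trimethoxybenzaldehyde
Product: 10 6-(benzyloxy)-7-methoxy-2,3-dimethyl-1-(3,4,5-trimethoxyphenyl)-1,2-dihydronaphthalene (racemic cis/trans mixture), via homoallylic alcohol 9 (not isolated)
Conditions: BF3·OEt2 (1.2 equiv), CH2Cl2, −40 to 0 °C, 7 added slowly to 8
Reagents that add atoms: none
Why: Proposed new method: BF3-activated 8 is attacked by the less substituted alkene carbon of 7 (future C2), the tertiary C3 cation loses a benzylic C4 proton to give homoallylic alcohol 9, and BF3 then ionises the C1 carbinol to a trimethoxybenzyl cation that is captured by C8a of ring A. The closest known reaction type is the Lewis-acid Prins (carbonyl-ene) addition followed by intramolecular Friedel–Crafts cyclialkylation used for 1-aryltetralins; new here is that alkene and arene sit in one partner, so the aldehyde carbon is inserted as a single ring atom. Ring B closes as a six-membered ring by Friedel–Crafts alkylation, the C4a–C8a bond of ring A lying inside the new ring (6-endo with respect to the arene), and the Z geometry at C3=C4 needed for closure is reachable by reversible protonation at C4. C1 and C2 are set under substrate control only (trans expected, the C1 aryl group anti to the C2 methyl), racemic, and neither matters because step 6 removes both. Required are Markovnikov addition through C2, secured by the tertiary C3 cation; closure para and not ortho to the benzyloxy group, secured by the stronger para activation and the crowding at C5; and ring closure ahead of a second intermolecular arylation, secured by the six-membered transition state and by adding 7 slowly to a slight excess of 8. Should ring A attack the aldehyde first, the diarylmethyl cation at C1 is closed by the alkene through C2 and the same ring B results.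

**Step 6**
Reactants: 10 6-(benzyloxy)-7-methoxy-2,3-dimethyl-1-(3,4,5-trimethoxyphenyl)-1,2-dihydronaphthalene
Product: 11 6-(benzyloxy)-7-methoxy-2,3-dimethyl-1-(3,4,5-trimethoxyphenyl)naphthalene
Conditions: DDQ (1.2 equiv), toluene, 80 °C
Reagents that add atoms: none
Why: Quinone dehydrogenation, DDQ abstracting the doubly benzylic C1 hydride and the cation losing the C2 proton, is the standard aromatisation of 1-aryl-1,2-dihydronaphthalenes, and both diastereomers of 10 give the same naphthalene.

**Step 7**
Reactants: 11 6-(benzyloxy)-7-methoxy-2,3-dimethyl-1-(3,4,5-trimethoxyphenyl)naphthalene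
Product: 12 3-methoxy-6,7-dimethyl-5-(3,4,5-trimethoxyphenyl)naphthalen-2-ol (the target; 6-hydroxy-7-methoxy-2,3-dimethyl-1-(3,4,5-trimethoxyphenyl)naphthalene in the numbering used above)
Conditions: H2 (1 atm), 10% Pd/C, EtOAc–MeOH, rt
Reagents that add atoms: none
Why: Catalytic hydrogenolysis cleaves the benzyl aryl ether at room temperature, conditions under which the naphthalene core and the aryl methyl ethers are inert.

**Compound list**

1 | isovanillin (3-hydroxy-4-methoxybenzaldehyde) | COc1ccc(C=O)cc1O | starting material
2 | 3-(benzyloxy)-4-methoxybenzaldehyde | COc1ccc(C=O)cc1OCc1ccccc1 | intermediate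
3 | [3-(benzyloxy)-4-methoxyphenyl]methanol | COc1ccc(CO)cc1OCc1ccccc1 | intermediate
4 | 2-(benzyloxy)-4-(bromomethyl)-1-methoxybenzene | COc1ccc(CBr)cc1OCc1ccccc1 | intermediate
5 | 2-bromobut-2-ene (commercial E/Z mixture) | CC=C(C)Br | starting material
6 | but-2-en-2-ylmagnesium bromide (E/Z mixture, not isolated) | CC=C(C)[Mg]Br | intermediate
7 | 2-(benzyloxy)-1-methoxy-4-(2-methylbut-2-en-1-yl)benzene (E/Z mixture) | CC=C(C)Cc1ccc(OC)c(OCc2ccccc2)c1 | intermediate
8 | 3,4,5-trimethoxybenzaldehyde | COc1cc(C=O)cc(OC)c1OC | starting material
9 | 4-[3-(benzyloxy)-4-methoxyphenyl]-2,3-dimethyl-1-(3,4,5-trimethoxyphenyl)but-3-en-1-ol (racemic, diastereomer and alkene-isomer mixture, not isolated) | COc1ccc(C=C(C)C(C)C(O)c2cc(OC)c(OC)c(OC)c2)cc1OCc1ccccc1 | intermediate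
10 | 6-(benzyloxy)-7-methoxy-2,3-dimethyl-1-(3,4,5-trimethoxyphenyl)-1,2-dihydronaphthalene (racemic, cis/trans mixture at C1/C2) | CC1=Cc2cc(OCc3ccccc3)c(OC)cc2C(c2cc(OC)c(OC)c(OC)c2)C1C | intermediate
11 | 6-(benzyloxy)-7-methoxy-2,3-dimethyl-1-(3,4,5-trimethoxyphenyl)naphthalene | COc1cc2c(-c3cc(OC)c(OC)c(OC)c3)c(C)c(C)cc2cc1OCc1ccccc1 | intermediate
12 | 3-methoxy-6,7-dimethyl-5-(3,4,5-trimethoxyphenyl)naphthalen-2-ol (CNP0280611.0) | COc1cc2c(-c3cc(OC)c(OC)c(OC)c3)c(C)c(C)cc2cc1O | target

**Step count**

Total step count: 7.
Longest linear sequence: 7 steps (1 to 12); 5 and 8 enter as purchased materials.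

**Steps most likely to fail**

Step 5 (proposed new method). The intermolecular Prins addition may be outrun by several processes:
- acid-induced migration or oligomerisation of the side-chain alkene;
- twofold arylation of the aldehyde by two molecules of 7;
- capture of the C3 cation by a second aldehyde or by an ortho carbon of ring C;
- disproportionation of the dihydronaphthalene once it has formed.

The fallback uses known chemistry. It sets out from alcohol 3 and comes back at 10, making the C1–C8a bond by organolithium addition at a position fixed by a bromine atom.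
- NBS in MeCN should brominate 3 para to the benzyloxy group to give [5-(benzyloxy)-2-bromo-4-methoxyphenyl]methanol F1.
- PBr3 converts it into 1-(benzyloxy)-4-bromo-5-(bromomethyl)-2-methoxybenzene F2.
- Copper-catalysed coupling with Grignard reagent 6, as in step 4, gives 1-(benzyloxy)-4-bromo-2-methoxy-5-(2-methylbut-2-en-1-yl)benzene F3; the aryl bromide is inert at low temperature.
- Bromine–lithium exchange with n-BuLi in THF at −78 °C gives [4-(benzyloxy)-5-methoxy-2-(2-methylbut-2-en-1-yl)phenyl]lithium F4.
- F4 adds to aldehyde 8 to give [4-(benzyloxy)-5-methoxy-2-(2-methylbut-2-en-1-yl)phenyl](3,4,5-trimethoxyphenyl)methanol F5.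
- Catalytic TsOH in CH2Cl2 ionises this diarylmethanol. The stabilised cation is closed by the alkene through C2 in a 6-endo cation–olefin cyclisation, and loss of the C4 proton delivers 10.

Step 4. Halogen–magnesium exchange and Wurtz-type homocoupling of the benzylic bromide, or its decomposition before coupling, may erode the cross-coupling. The fallback reverses the polarity of the partners; it sets out from 4 and 5 and comes back at 7. Zinc dust with LiCl in THF at 0 °C inserts into the C–Br bond of 4 to give [3-(benzyloxy)-4-methoxybenzyl]zinc bromide F6. Negishi coupling of F6 with 5 under Pd(PPh3)4 (zerovalent palladium, 5 mol %) in THF at 50 °C gives 7, so no Grignard reagent meets the benzylic bromide.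

Step 6. Hydride abstraction by DDQ at the O–CH2Ph group, or further oxidation of the electron-rich rings, may compete with dehydrogenation of ring B. The fallback replaces the quinone by heterogeneous catalytic dehydrogenation; it sets out from 10 and comes back at 12. Compound 10 is heated with 10% Pd/C in mesitylene at reflux under argon, which aromatises ring B to 11 while the hydrogen released begins to cleave the benzyl ether. The cooled suspension is then stirred under H2 to complete the debenzylation. No compound outside the list is made (entry F0).

**Further compounds**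

F1 | step 5 | [5-(benzyloxy)-2-bromo-4-methoxyphenyl]methanol | COc1cc(Br)c(CO)cc1OCc1ccccc1
F2 | step 5 | 1-(benzyloxy)-4-bromo-5-(bromomethyl)-2-methoxybenzene | COc1cc(Br)c(CBr)cc1OCc1ccccc1
F3 | step 5 | 1-(benzyloxy)-4-bromo-2-methoxy-5-(2-methylbut-2-en-1-yl)benzene (E/Z mixture) | CC=C(C)Cc1cc(OCc2ccccc2)c(OC)cc1Br
F4 | step 5 | [4-(benzyloxy)-5-methoxy-2-(2-methylbut-2-en-1-yl)phenyl]lithium (E/Z mixture) | CC=C(C)Cc1cc(OCc2ccccc2)c(OC)cc1[Li]
F5 | step 5 | [4-(benzyloxy)-5-methoxy-2-(2-methylbut-2-en-1-yl)phenyl](3,4,5-trimethoxyphenyl)methanol (racemic, E/Z mixture) | CC=C(C)Cc1cc(OCc2ccccc2)c(OC)cc1C(O)c1cc(OC)c(OC)c(OC)c1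
F6 | step 4 | [3-(benzyloxy)-4-methoxybenzyl]zinc bromide | Br[Zn]Cc1ccc(OC)c(OCc2ccccc2)c1
F0 | step 6 | none | none
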